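One mole of reagent consumed takes one mole of substrate into a product, so we count target per mole of reagent consumed.

| flask | substrate | reagent | remark | time |
|---|---|---|---|---|
| cedar | 0.55 M | 0.41 M | run made earlier |  |
| elm | 0.86 M | 0.41 M | run made earlier |  |
| flask | 0.39 M | 0.410 M |  | 15 min |

| run | time / min | target / % | isomer of the product / % |
|---|---|---|---|
| cedar | 2.00 | 19 | 31 |
| cedar | 4.00 | 18 | 36 |
| cedar | 5.00 | 22 | 41 |
| cedar | 8.00 | 19 | 42 |
| cedar | 10.0 | 21 | 43 |
| elm | 0.833 | 11 | 16 |
| elm | 2.50 | 13 | 25 |
| elm | 4.00 | 15 | 30 |
| elm | 6.00 | 16 | 26 |
| elm | 10.0 | 16 | 29 |

(each reading ± 1.5 percentage points)

- amount of target in the flask at 15 min, in percent of the substrate charged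
- amount of isomer of the product in the flask at 15 min, in percent of the substrate charged
- concentration of reagent at 15 min, in M

- reactions considered so far: substrate + reagent -> second isomer; substrate + reagent -> target; substrate + reagent -> isomer of the product

All the steps considered start from substrate + reagent. If each goes with the same product of concentrations, their split holds at any charge, so we freeze it. The late cedar and elm readings level off within their scatter, and their charges let the reagent convert at most 74.5 % and 47.7 % of the substrate. Taking the reagent as consumed there, the last two target readings give shares of 26.8 % in cedar and 33.6 % in elm. Their mean, 30.2 %, is our target share, the target formed per reagent consumed, a selectivity.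

In this flask substrate is the limiting reagent, 0.39 M against 0.410 M. Full conversion at elm's share therefore gives a ceiling of 33.6 % target.

For the floor we need a rate: one second-order constant for the steps taken together, read with the scatter of the readings. The first readings, set against the late ones, give 1.65 /M/min in elm and 2.51 /M/min in cedar. We take the lower. Reagent stays ahead of substrate in this flask, so reckoning with equal charges overstates what remains: with the lower constant we reckon at most 9.39 % of the substrate at 15 min. Cedar's share on the converted part gives our floor of 24.3 %. Our mean share on that part gives 27.4 %.

The forecast says 22 % target, 54 % isomer of the product and 0.05 M reagent, on the ground that “the second isomer rises as substrate concentration falls”. Its target stands below our floor.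

The flask gives 28.0 % target, 53.4 % isomer of the product and 0.0402 M reagent.

    substrate + reagent → second isomer (k = 0.300 /M/min)
    substrate + reagent → target (k = 0.630 /M/min)
    substrate + reagent → isomer of the product (k = 1.20 /M/min)

At 15.0 min this flask holds 5.2 % of its substrate, and our share on the converted rest gives 28.6 % target. A neighbour charged with 0.98 M substrate stands at 15.0 min with reagent at 2.94 × 10⁻⁹ M, so we reckon our share on its charge ratio, 12.6 %, and that neighbour holds 12.4 % target.

The earlier runs and the new flask were computed from invented constants, and the scatter is random.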